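## Retrosynthetic overview
1. Target ⇒ its octabenzyl ether (global hydrogenolysis comes last) ⇒ (2R)-flavan-3-one, with the C3 carbinol made by catalyst-controlled ketone reduction.
2. Key disconnection C4–C4a. C4 is made electrophilic as an α-oxo gold carbene, an enolonium equivalent of the C3 ketone generated by oxidising a terminal alkyne. The ortho carbon of ring A attacks it, so two natively nucleophilic carbons are joined.
3. (S)-Aryl propargyl ether ⇒ C2–O1 bond, by enantioconvergent Cu-catalysed propargylic etherification of a racemic propargylic acetate with 3,5-digalloylated phloroglucinol.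
4. Both gallates go onto phloroglucinol at the very start, so neither ring A nor the 3-OH ever needs a protecting group.
5. Ring order: rings A, B and both galloyl rings are bought. The pyran ring C is the only ring formed, in the key step.

Assumption: the (R,R)-antipode of Ph-pybox is taken to give the (S)-ether 8; if the sense of induction is the opposite, the equally available (S,S)-ligand is used and nothing else changes. Flavan numbering O1, C2, C3, C4, C4a is used throughout.

## Route

Step 1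
Reactants: 1 phloroglucinol; 2 3,4,5-tris(benzyloxy)benzoic acid (2.0 equiv)
Product: 3 5-hydroxybenzene-1,3-diyl bis[3,4,5-tris(benzyloxy)benzoate]
Conditions: DCC (2.1 equiv), DMAP (0.2 equiv), THF–CH2Cl2, 0 °C → rt
Reagents that add atoms: none
Why: Steglich esterification of C3-symmetric phloroglucinol, where only the degree of acylation matters, so the diester (statistical maximum about 44 %) is separated by chromatography from mono- and triester, and no stereocentre is formed.

Step 2
Reactants: 4 3,4-bis(benzyloxy)benzaldehyde; 5 ethynylmagnesium bromide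
Product: 7 (±)-1-[3,4-bis(benzyloxy)phenyl]prop-2-yn-1-yl acetate, via bromomagnesium propargylic alkoxide 6 (not isolated)
Conditions: 5 (1.2 equiv), THF, 0 °C; then Ac2O (1.5 equiv), 0 °C → rt
Reagents that add atoms: acetic anhydride, CC(=O)OC(C)=O
Why: Grignard 1,2-addition to a non-enolisable aldehyde followed by O-acylation of the alkoxide in the same flask, leaving the new centre deliberately racemic because the next step is enantioconvergent.

Step 3
Reactants: 3 5-hydroxybenzene-1,3-diyl bis[3,4,5-tris(benzyloxy)benzoate]; 7 (±)-1-[3,4-bis(benzyloxy)phenyl]prop-2-yn-1-yl acetate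
Product: 8 5-{(1S)-1-[3,4-bis(benzyloxy)phenyl]prop-2-yn-1-yloxy}benzene-1,3-diyl bis[3,4,5-tris(benzyloxy)benzoate]
Conditions: CuOTf·½C6H6 (5 mol %), (R,R)-Ph-pybox (10 mol %), iPr2NEt (1.2 equiv), THF, −20 °C, Ar
Reagents that add atoms: none
Why: Copper-catalysed asymmetric propargylic substitution with a phenol nucleophile, in which both enantiomers of 7 are ionised by the chiral catalyst and converge, the pybox ligand allows O-attack on one face only and so sets the future C2 (S here, R in the flavan after the CIP priority change), and the two acyloxy groups make ring A too poor a carbon nucleophile for competing C-alkylation.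

Step 4
Reactants: 8 5-{(1S)-1-[3,4-bis(benzyloxy)phenyl]prop-2-yn-1-yloxy}benzene-1,3-diyl bis[3,4,5-tris(benzyloxy)benzoate]
Product: 10 (2R)-2-[3,4-bis(benzyloxy)phenyl]-3-oxochromane-5,7-diyl bis[3,4,5-tris(benzyloxy)benzoate], via α-oxo gold carbene 9 (not isolated)
Conditions: Me4tBuXPhosAuNTf2 (5 mol %), 2,6-dichloropyridine N-oxide (1.3 equiv, added over 2 h), 4 Å MS, DCE, rt
Reagents that add atoms: 2,6-dichloropyridine N-oxide, [O-][n+]1c(Cl)cccc1Cl
Why: Gold-catalysed alkyne oxidation with Friedel–Crafts closure (the known conversion of aryl propargyl ethers into chroman-3-ones), in which N-oxide attack at the internal alkyne carbon and N–O cleavage make the terminal carbon an α-oxo gold carbene (enolonium equivalent at C4) that is trapped in a six-membered closure by either of the two equivalent ortho carbons of ring A, while the neutral medium and the non-basic 2,6-dichloropyridine leave the C2 stereocentre untouched.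

Step 5
Reactants: 10 (2R)-2-[3,4-bis(benzyloxy)phenyl]-3-oxochromane-5,7-diyl bis[3,4,5-tris(benzyloxy)benzoate]
Product: 11 (2R,3S)-2-[3,4-bis(benzyloxy)phenyl]-3-hydroxychromane-5,7-diyl bis[3,4,5-tris(benzyloxy)benzoate]
Conditions: Me-CBS (0.3 equiv, with the enantiomer chosen for 3S), BH3·SMe2 (1.0 equiv), THF–toluene, −30 °C; then H2O
Reagents that add atoms: none
Why: Corey–Bakshi–Shibata reduction in which the branched C2 side is the large group and the C4 methylene the small one, so the chosen catalyst enantiomer delivers hydride to the face that gives the (3S)-carbinol, which is the 2,3-trans alcohol from (2R)-10, under base-free conditions that neither epimerise C2 nor touch the aryl esters, and any (2S)-ketone carried over from step 3 ends up as the separable cis diastereomer.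

Step 6
Reactants: 11 (2R,3S)-2-[3,4-bis(benzyloxy)phenyl]-3-hydroxychromane-5,7-diyl bis[3,4,5-tris(benzyloxy)benzoate]
Product: 12 (+)-catechin 5,7-di-O-gallate, (2R,3S)
Conditions: H2 (1 atm), 20 % Pd(OH)2/C, THF–EtOAc, rt
Reagents that add atoms: none
Why: Global hydrogenolysis of the eight O-benzyl ethers over Pearlman's catalyst, in which the aryl esters, the secondary alcohol and both stereocentres are inert in a non-nucleophilic solvent and the cyclic C2–O1 bond is cleaved far more slowly than the acyclic benzyl ethers.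

## Compound list
1 | phloroglucinol | Oc1cc(O)cc(O)c1 | starting material
2 | 3,4,5-tris(benzyloxy)benzoic acid | OC(=O)c1cc(OCc2ccccc2)c(OCc2ccccc2)c(OCc2ccccc2)c1 | starting material
3 | 5-hydroxybenzene-1,3-diyl bis[3,4,5-tris(benzyloxy)benzoate] | Oc1cc(OC(=O)c2cc(OCc3ccccc3)c(OCc3ccccc3)c(OCc3ccccc3)c2)cc(OC(=O)c2cc(OCc3ccccc3)c(OCc3ccccc3)c(OCc3ccccc3)c2)c1 | intermediate
4 | 3,4-bis(benzyloxy)benzaldehyde | O=Cc1ccc(OCc2ccccc2)c(OCc2ccccc2)c1 | starting material
5 | ethynylmagnesium bromide (0.5 M in THF) | C#C[Mg]Br | starting material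
6 | bromomagnesium 1-[3,4-bis(benzyloxy)phenyl]prop-2-yn-1-olate (racemic, not isolated) | C#CC(O[Mg]Br)c1ccc(OCc2ccccc2)c(OCc2ccccc2)c1 | intermediate
7 | (±)-1-[3,4-bis(benzyloxy)phenyl]prop-2-yn-1-yl acetate | C#CC(OC(C)=O)c1ccc(OCc2ccccc2)c(OCc2ccccc2)c1 | intermediate
8 | 5-{(1S)-1-[3,4-bis(benzyloxy)phenyl]prop-2-yn-1-yloxy}benzene-1,3-diyl bis[3,4,5-tris(benzyloxy)benzoate] | C#C[C@H](Oc1cc(OC(=O)c2cc(OCc3ccccc3)c(OCc3ccccc3)c(OCc3ccccc3)c2)cc(OC(=O)c2cc(OCc3ccccc3)c(OCc3ccccc3)c(OCc3ccccc3)c2)c1)c1ccc(OCc2ccccc2)c(OCc2ccccc2)c1 | intermediate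
9 | α-oxo gold carbene [(Me4tBuXPhos)Au=CH–C(=O)–CH(ArB)(OArA)]+ NTf2−, (R) at the ether carbon (not isolated) | O=C(C=[Au][P+](C(C)(C)C)(C(C)(C)C)c1c(C)c(C)c(C)c(C)c1-c1c(C(C)C)cc(C(C)C)cc1C(C)C)[C@H](Oc1cc(OC(=O)c2cc(OCc3ccccc3)c(OCc3ccccc3)c(OCc3ccccc3)c2)cc(OC(=O)c2cc(OCc3ccccc3)c(OCc3ccccc3)c(OCc3ccccc3)c2)c1)c1ccc(OCc2ccccc2)c(OCc2ccccc2)c1.O=S(=O)([N-]S(=O)(=O)C(F)(F)F)C(F)(F)F | intermediate
10 | (2R)-2-[3,4-bis(benzyloxy)phenyl]-3-oxochromane-5,7-diyl bis[3,4,5-tris(benzyloxy)benzoate] | O=C(Oc1cc(OC(=O)c2cc(OCc3ccccc3)c(OCc3ccccc3)c(OCc3ccccc3)c2)c2c(c1)O[C@H](c1ccc(OCc3ccccc3)c(OCc3ccccc3)c1)C(=O)C2)c1cc(OCc2ccccc2)c(OCc2ccccc2)c(OCc2ccccc2)c1 | intermediate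
11 | (2R,3S)-2-[3,4-bis(benzyloxy)phenyl]-3-hydroxychromane-5,7-diyl bis[3,4,5-tris(benzyloxy)benzoate] | O=C(Oc1cc(OC(=O)c2cc(OCc3ccccc3)c(OCc3ccccc3)c(OCc3ccccc3)c2)c2c(c1)O[C@H](c1ccc(OCc3ccccc3)c(OCc3ccccc3)c1)[C@@H](O)C2)c1cc(OCc2ccccc2)c(OCc2ccccc2)c(OCc2ccccc2)c1 | intermediate
12 | (+)-catechin 5,7-di-O-gallate, (2R,3S) | O=C(Oc1cc(OC(=O)c2cc(O)c(O)c(O)c2)c2c(c1)O[C@H](c1ccc(O)c(O)c1)[C@@H](O)C2)c1cc(O)c(O)c(O)c1 | target

## Step count and weak points
Total step count: 6. Longest linear sequence: 5 steps (4 → 7 → 8 → 10 → 11 → 12, or equally 1 → 3 → 8 → 10 → 11 → 12).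

**Step 4 is the most likely to fail.**
- Cationic gold may ionise the doubly activated C2–O bond, which would racemise C2 or expel phenol 3.
- Carbene 9 may be over-oxidised to the glyoxal.
- The electron-rich ring B may trap the carbene in a five-membered closure to a 2-indanone.
- Plain hydroarylation may outrun the oxidation.

The fallback sets out from 8 and comes back at 11, bypassing 9 and 10. Without oxidant, IPrAuNTf2 (2 mol %, CH2Cl2, rt) converts 8 by 6-endo-dig hydroarylation into the flav-3-ene (2S)-2-[3,4-bis(benzyloxy)phenyl]-2H-chromene-5,7-diyl bis[3,4,5-tris(benzyloxy)benzoate] F1. BH3·SMe2 (THF, 0 °C) then adds syn across C3=C4 from the face opposite the 2-aryl group. Boron goes to C3, away from the benzylic carbon and next to the allylic oxygen, giving the trans-borane (2S,3S)-2-[3,4-bis(benzyloxy)phenyl]-3-boranylchromane-5,7-diyl bis[3,4,5-tris(benzyloxy)benzoate] F2. H2O2 in pH 7 buffer oxidises the C–B bond with retention to 11.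

**Step 5 is second.** Hydride must arrive on the face syn to the 2-aryl group. This goes against the intrinsic bias of this ketone, since bulky hydrides give the cis alcohol, so catalyst control may be incomplete. The fallback sets out from 10 and comes back at 11, and it uses the intrinsic bias and then inverts.
- L-Selectride (THF, −78 °C, non-oxidative work-up) gives the cis alcohol (2R,3R)-2-[3,4-bis(benzyloxy)phenyl]-3-hydroxychromane-5,7-diyl bis[3,4,5-tris(benzyloxy)benzoate] F3.
- A Mitsunobu reaction with chloroacetic acid (PPh3, DIAD, toluene, 0 °C) inverts C3 to the trans ester (2R,3S)-2-[3,4-bis(benzyloxy)phenyl]-3-(chloroacetoxy)chromane-5,7-diyl bis[3,4,5-tris(benzyloxy)benzoate] F4.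
- Thiourea (NaHCO3, THF–EtOH, 40 °C) removes only the chloroacetyl group, by S-alkylation and cyclisation, and leaves the aryl gallates in place, giving 11.

**Step 3 is third.** The bulky, weakly nucleophilic phenol 3 may react slowly. The electron-rich acetate may undergo an uncatalysed racemic background substitution, and the ee may be moderate. The fallback sets out from 7 and comes back at 8. It replaces enantioconvergent catalysis by resolution followed by stereospecific substitution.
- Novozym 435 (phosphate buffer pH 7/MTBE, 30 °C, stopped near 50 % conversion) hydrolyses the fast-reacting enantiomer to (R)-1-[3,4-bis(benzyloxy)phenyl]prop-2-yn-1-ol F5.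
- It leaves behind (S)-1-[3,4-bis(benzyloxy)phenyl]prop-2-yn-1-yl acetate F6.
- Mitsunobu etherification of F5 with phenol 3 (PPh3, DIAD, toluene, −20 °C) proceeds with inversion to give 8.

## Further compounds
F1 | step 4 | (2S)-2-[3,4-bis(benzyloxy)phenyl]-2H-chromene-5,7-diyl bis[3,4,5-tris(benzyloxy)benzoate] | O=C(Oc1cc(OC(=O)c2cc(OCc3ccccc3)c(OCc3ccccc3)c(OCc3ccccc3)c2)c2c(c1)O[C@H](c1ccc(OCc3ccccc3)c(OCc3ccccc3)c1)C=C2)c1cc(OCc2ccccc2)c(OCc2ccccc2)c(OCc2ccccc2)c1
F2 | step 4 | (2S,3S)-2-[3,4-bis(benzyloxy)phenyl]-3-boranylchromane-5,7-diyl bis[3,4,5-tris(benzyloxy)benzoate] | O=C(Oc1cc(OC(=O)c2cc(OCc3ccccc3)c(OCc3ccccc3)c(OCc3ccccc3)c2)c2c(c1)O[C@H](c1ccc(OCc3ccccc3)c(OCc3ccccc3)c1)[C@@H](B)C2)c1cc(OCc2ccccc2)c(OCc2ccccc2)c(OCc2ccccc2)c1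
F3 | step 5 | (2R,3R)-2-[3,4-bis(benzyloxy)phenyl]-3-hydroxychromane-5,7-diyl bis[3,4,5-tris(benzyloxy)benzoate] | O=C(Oc1cc(OC(=O)c2cc(OCc3ccccc3)c(OCc3ccccc3)c(OCc3ccccc3)c2)c2c(c1)O[C@H](c1ccc(OCc3ccccc3)c(OCc3ccccc3)c1)[C@H](O)C2)c1cc(OCc2ccccc2)c(OCc2ccccc2)c(OCc2ccccc2)c1
F4 | step 5 | (2R,3S)-2-[3,4-bis(benzyloxy)phenyl]-3-(chloroacetoxy)chromane-5,7-diyl bis[3,4,5-tris(benzyloxy)benzoate] | O=C(Oc1cc(OC(=O)c2cc(OCc3ccccc3)c(OCc3ccccc3)c(OCc3ccccc3)c2)c2c(c1)O[C@H](c1ccc(OCc3ccccc3)c(OCc3ccccc3)c1)[C@@H](OC(=O)CCl)C2)c1cc(OCc2ccccc2)c(OCc2ccccc2)c(OCc2ccccc2)c1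
F5 | step 3 | (R)-1-[3,4-bis(benzyloxy)phenyl]prop-2-yn-1-ol | C#C[C@@H](O)c1ccc(OCc2ccccc2)c(OCc2ccccc2)c1
F6 | step 3 | (S)-1-[3,4-bis(benzyloxy)phenyl]prop-2-yn-1-yl acetate | C#C[C@H](OC(C)=O)c1ccc(OCc2ccccc2)c(OCc2ccccc2)c1
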